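**Retrosynthetic overview**
1. Target 19 ← lipase removal of the two catechol acetates from 18 ← one double oxidation of diol 17 that unveils both aldehydes together.
2. 17 ← Mitsunobu ester bond (C5–O) between acid 12 and 2-(3,4-diacetoxyphenyl)ethanol 15 (from 3,4-dihydroxyphenylacetic acid).
3. 12 ← opening of δ-lactone 9 (lactone C=O becomes the methyl ester, ring CH2O becomes the C5 acid); C2 ← anti-selective hydroxymethylation of the enolate of lactone 7.
4. C3 ← Rh/(S)-BINAP conjugate addition of alkenylboronate 5 to 5,6-dihydro-2H-pyran-2-one; the ethylidene geometry is fixed beforehand in (Z)-2-iodobut-2-en-1-ol from crotonaldehyde.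
5. Rings: none is built. The arene and the pyranone ring are bought; the lactone is a temporary scaffold, opened in step 8.

Assumption: C2, the CH(CHO)CO2Me carbon, is enolisable, so it is carried as a silyloxymethyl ester, becomes the aldehyde only in step 14, and 18 and 19 are handled cold without base or silica. TBS = tert-butyldimethylsilyl.

**Step 1**
Reactants: 1 (2E)-but-2-enal
Product: 2 (2Z)-2-iodobut-2-enal
Conditions: I2, K2CO3, DMAP (cat.), THF/H2O 1:1, rt
Reagents that add atoms: iodine, II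
Why: Amine-catalysed α-iodination of an enal (conjugate addition, iodination, elimination) gives the thermodynamically favoured isomer with CHO trans to CH3, which is the geometry the target enal needs.

**Step 2**
Reactants: 2 (2Z)-2-iodobut-2-enal
Product: 3 (2Z)-2-iodobut-2-en-1-ol
Conditions: NaBH4, CeCl3·7H2O, MeOH, 0 °C
Reagents that add atoms: none
Why: Luche reduction gives clean 1,2-reduction without touching the C–I bond or the alkene geometry.

**Step 3**
Reactants: 3 (2Z)-2-iodobut-2-en-1-ol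
Product: 4 tert-butyl{[(2Z)-2-iodobut-2-en-1-yl]oxy}dimethylsilane
Conditions: TBSCl, imidazole, CH2Cl2, 0 °C to rt
Reagents that add atoms: tert-butyldimethylsilyl chloride, CC(C)(C)[Si](C)(C)Cl
Why: Standard silylation of a primary allylic alcohol.

**Step 4**
Reactants: 4 tert-butyl{[(2Z)-2-iodobut-2-en-1-yl]oxy}dimethylsilane
Product: 5 tert-butyldimethyl{[(2E)-2-(4,4,5,5-tetramethyl-1,3,2-dioxaborolan-2-yl)but-2-en-1-yl]oxy}silane
Conditions: B2pin2, PdCl2(PPh3)2 (3 mol%), PPh3, KOPh, toluene, 50 °C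
Reagents that add atoms: bis(pinacolato)diboron, CC1(C)OB(OC1(C)C)B1OC(C)(C)C(C)(C)O1
Why: Miyaura borylation of an alkenyl iodide goes with retention, so boron sits cis to CH3 (the descriptor changes to E only because of CIP priorities).

**Step 5**
Reactants: 5 alkenyl pinacolboronate (2 equiv); 6 5,6-dihydro-2H-pyran-2-one
Product: 7 (4S)-4-[(2E)-1-(TBSO)but-2-en-2-yl]oxan-2-one
Conditions: [RhCl(C2H4)2]2 (2.5 mol%), (S)-BINAP (5.5 mol%), aq. KOH (10 mol%), 1,4-dioxane/H2O 10:1, 60 °C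
Reagents that add atoms: none
Why: Hayashi–Miyaura asymmetric 1,4-addition, in which the (S)-BINAP–Rh alkenyl species adds to one enantioface of the lactone (same facial sense as in the (S)-3-arylcyclohexanone series), sets the first stereocentre C3 as (4S) with the alkene geometry retained.

**Step 6**
Reactants: 7 (4S)-4-[(2E)-1-(TBSO)but-2-en-2-yl]oxan-2-one
Product: 8 (3S,4S)-4-[(2E)-1-(TBSO)but-2-en-2-yl]-3-(hydroxymethyl)oxan-2-one (3,4-trans)
Conditions: LDA, THF, −78 °C; CH2O (gas, from cracked paraformaldehyde), −78 to −30 °C; aq. NH4Cl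
Reagents that add atoms: formaldehyde, C=O
Why: Aldol reaction of the lithium lactone enolate with formaldehyde, which enters anti to the bulky C4 alkenyl group and so sets C2 as the 3,4-trans isomer (also the thermodynamic one).

**Step 7**
Reactants: 8 trans-hydroxymethyl lactone
Product: 9 (3S,4S)-4-[(2E)-1-(TBSO)but-2-en-2-yl]-3-[(TBSO)methyl]oxan-2-one
Conditions: TBSCl, imidazole, DMF, rt
Reagents that add atoms: tert-butyldimethylsilyl chloride, CC(C)(C)[Si](C)(C)Cl
Why: Silylation of the primary alcohol blocks retro-aldol and dehydration and keeps C1 at the alcohol level.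

**Step 8**
Reactants: 9 bis-silylated lactone
Product: 11 methyl (2S,3S)-3-[(2E)-1-(TBSO)but-2-en-2-yl]-5-hydroxy-2-[(TBSO)methyl]pentanoate, via lithium carboxylate 10 (not isolated)
Conditions: LiOH·H2O (1.05 equiv), THF/H2O, 0 °C; evaporate; MeI, DMF, rt; used at once
Reagents that add atoms: lithium hydroxide, [Li+].[OH-]; iodomethane, CI
Why: Saponification of the δ-lactone followed by SN2 O-methylation of the carboxylate opens the ring without any enolate, so C2 is untouched.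

**Step 9**
Reactants: 11 δ-hydroxy methyl ester
Product: 12 (3S,4S)-3-[(2E)-1-(TBSO)but-2-en-2-yl]-5-methoxy-5-oxo-4-[(TBSO)methyl]pentanoic acid
Conditions: TEMPO (cat.), PhI(OAc)2, MeCN/H2O 1:1, rt
Reagents that add atoms: water, O
Why: TEMPO/PhI(OAc)2 oxidation takes the primary alcohol through the aldehyde hydrate to the acid under conditions that spare silyl ethers, the alkene and C2.

**Step 10**
Reactants: 13 (3,4-dihydroxyphenyl)acetic acid
Product: 14 [3,4-bis(acetyloxy)phenyl]acetic acid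
Conditions: Ac2O, pyridine, 0 °C to rt; then H2O
Reagents that add atoms: acetic anhydride, CC(=O)OC(C)=O
Why: Acetylation of both phenols, with the mixed anhydride at the acid hydrolysed on aqueous work-up.

**Step 11**
Reactants: 14 [3,4-bis(acetyloxy)phenyl]acetic acid
Product: 15 4-(2-hydroxyethyl)-1,2-phenylene diacetate
Conditions: BH3·THF, THF, 0 °C; H2O quench
Reagents that add atoms: none
Why: Borane reduces the carboxylic acid (via the acyloxyborane) much faster than the aryl acetates.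

**Step 12**
Reactants: 12 acid; 15 4-(2-hydroxyethyl)-1,2-phenylene diacetate
Product: 16 5-{2-[3,4-bis(acetyloxy)phenyl]ethyl} 1-methyl (2S,3S)-3-[(2E)-1-(TBSO)but-2-en-2-yl]-2-[(TBSO)methyl]pentanedioate
Conditions: PPh3, DIAD, THF, 0 °C to rt
Reagents that add atoms: none
Why: Mitsunobu esterification activates the primary alcohol under neutral conditions and avoids acyl-transfer catalysts that could scramble the aryl acetates.

**Step 13**
Reactants: 16 bis-silyl ether
Product: 17 5-{2-[3,4-bis(acetyloxy)phenyl]ethyl} 1-methyl (2S,3S)-3-[(2E)-1-hydroxybut-2-en-2-yl]-2-(hydroxymethyl)pentanedioate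
Conditions: HF·pyridine, pyridine, THF, 0 °C to rt; crude diol used at once
Reagents that add atoms: none
Why: Buffered fluoride desilylation removes both primary TBS groups and leaves the esters and aryl acetates intact.

**Step 14**
Reactants: 17 diol
Product: 18 5-{2-[3,4-bis(acetyloxy)phenyl]ethyl} 1-methyl (2S,3S)-2-formyl-3-[(2E)-1-oxobut-2-en-2-yl]pentanedioate
Conditions: Dess–Martin periodinane (3.5 equiv), NaHCO3, CH2Cl2, 0 °C; cold pH 7 Na2S2O3 work-up, no silica
Reagents that add atoms: none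
Why: Dess–Martin oxidation with excess reagent binds both hydroxyls before either is oxidised, so no hydroxy-aldehyde (lactol) persists, while the bicarbonate buffer protects the new formyl ester centre C2 and the E-enal geometry is carried over from the allylic alcohol.

**Step 15**
Reactants: 18 dialdehyde diacetate
Product: 19 5-[2-(3,4-dihydroxyphenyl)ethyl] 1-methyl (2S,3S)-2-formyl-3-[(2E)-1-oxobut-2-en-2-yl]pentanedioate (target)
Conditions: lipase (immobilised Candida antarctica lipase B), n-BuOH, t-BuOMe, 30 °C; filter off enzyme, evaporate cold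
Reagents that add atoms: none
Why: Lipase-catalysed alcoholysis (transesterification to n-butanol) cleaves the activated aryl acetates under neutral, non-aqueous conditions that spare the two alkyl esters, both aldehydes and the labile C2 centre.

**Compound list**
1 | (2E)-but-2-enal (crotonaldehyde) | C/C=C/C=O | starting material
2 | (2Z)-2-iodobut-2-enal | C/C=C(/C=O)I | intermediate
3 | (2Z)-2-iodobut-2-en-1-ol | C/C=C(/CO)I | intermediate
4 | tert-butyl{[(2Z)-2-iodobut-2-en-1-yl]oxy}dimethylsilane | C/C=C(/CO[Si](C)(C)C(C)(C)C)I | intermediate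
5 | tert-butyldimethyl{[(2E)-2-(4,4,5,5-tetramethyl-1,3,2-dioxaborolan-2-yl)but-2-en-1-yl]oxy}silane | C/C=C(/CO[Si](C)(C)C(C)(C)C)B1OC(C)(C)C(C)(C)O1 | intermediate
6 | 5,6-dihydro-2H-pyran-2-one | O=C1C=CCCO1 | starting material
7 | (4S)-4-[(2E)-1-(TBSO)but-2-en-2-yl]oxan-2-one | C/C=C(/CO[Si](C)(C)C(C)(C)C)[C@@H](CCO1)CC1=O | intermediate
8 | (3S,4S)-4-[(2E)-1-(TBSO)but-2-en-2-yl]-3-(hydroxymethyl)oxan-2-one | C/C=C(/CO[Si](C)(C)C(C)(C)C)[C@@H](CCO1)[C@@H](CO)C1=O | intermediate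
9 | (3S,4S)-4-[(2E)-1-(TBSO)but-2-en-2-yl]-3-[(TBSO)methyl]oxan-2-one | C/C=C(/CO[Si](C)(C)C(C)(C)C)[C@@H](CCO1)[C@@H](CO[Si](C)(C)C(C)(C)C)C1=O | intermediate
10 | lithium (2S,3S)-3-[(2E)-1-(TBSO)but-2-en-2-yl]-5-hydroxy-2-[(TBSO)methyl]pentanoate | [Li+].C/C=C(/CO[Si](C)(C)C(C)(C)C)[C@@H](CCO)[C@@H](CO[Si](C)(C)C(C)(C)C)C([O-])=O | intermediate (not isolated)
11 | methyl (2S,3S)-3-[(2E)-1-(TBSO)but-2-en-2-yl]-5-hydroxy-2-[(TBSO)methyl]pentanoate | C/C=C(/CO[Si](C)(C)C(C)(C)C)[C@@H](CCO)[C@@H](CO[Si](C)(C)C(C)(C)C)C(=O)OC | intermediate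
12 | (3S,4S)-3-[(2E)-1-(TBSO)but-2-en-2-yl]-5-methoxy-5-oxo-4-[(TBSO)methyl]pentanoic acid | C/C=C(/CO[Si](C)(C)C(C)(C)C)[C@@H](CC(=O)O)[C@@H](CO[Si](C)(C)C(C)(C)C)C(=O)OC | intermediate
13 | (3,4-dihydroxyphenyl)acetic acid | OC(=O)Cc1ccc(O)c(O)c1 | starting material
14 | [3,4-bis(acetyloxy)phenyl]acetic acid | OC(=O)Cc1ccc(OC(C)=O)c(OC(C)=O)c1 | intermediate
15 | 4-(2-hydroxyethyl)-1,2-phenylene diacetate | OCCc1ccc(OC(C)=O)c(OC(C)=O)c1 | intermediate
16 | 5-{2-[3,4-bis(acetyloxy)phenyl]ethyl} 1-methyl (2S,3S)-3-[(2E)-1-(TBSO)but-2-en-2-yl]-2-[(TBSO)methyl]pentanedioate | C/C=C(/CO[Si](C)(C)C(C)(C)C)[C@@H](CC(=O)OCCc1ccc(OC(C)=O)c(OC(C)=O)c1)[C@@H](CO[Si](C)(C)C(C)(C)C)C(=O)OC | intermediate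
17 | 5-{2-[3,4-bis(acetyloxy)phenyl]ethyl} 1-methyl (2S,3S)-3-[(2E)-1-hydroxybut-2-en-2-yl]-2-(hydroxymethyl)pentanedioate | C/C=C(/CO)[C@@H](CC(=O)OCCc1ccc(OC(C)=O)c(OC(C)=O)c1)[C@@H](CO)C(=O)OC | intermediate
18 | 5-{2-[3,4-bis(acetyloxy)phenyl]ethyl} 1-methyl (2S,3S)-2-formyl-3-[(2E)-1-oxobut-2-en-2-yl]pentanedioate | C/C=C(/C=O)[C@@H](CC(=O)OCCc1ccc(OC(C)=O)c(OC(C)=O)c1)[C@@H](C=O)C(=O)OC | intermediate
19 | 5-[2-(3,4-dihydroxyphenyl)ethyl] 1-methyl (2S,3S)-2-formyl-3-[(2E)-1-oxobut-2-en-2-yl]pentanedioate | C/C=C(/C=O)[C@@H](CC(=O)OCCc1ccc(O)c(O)c1)[C@@H](C=O)C(=O)OC | target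

**Totals**
Total steps: 15. Longest linear sequence: 13 (steps 1–9 and 12–15); steps 10–11 make the aryl fragment.

**Three steps most likely to fail**

Step 5. The 1,1-disubstituted alkenylboronate is hindered; slow transmetalation, protodeboronation or β-oxygen elimination from the alkenyl–rhodium species could erode yield. The fallback sets out from 4 and returns at 7, setting C3 by organocatalysis instead. Heck coupling of 4 with acrolein (Pd(OAc)2, Bu4NCl, NaHCO3, DMF, rt) gives (2E,4E)-4-[(TBSO)methyl]hexa-2,4-dienal F1. Iminium-catalysed Michael addition of dimethyl malonate with (R)-2-{bis[3,5-bis(trifluoromethyl)phenyl][(trimethylsilyl)oxy]methyl}pyrrolidine (EtOH, 0 °C) gives the 1,4-adduct dimethyl 2-[(3S,4E)-4-[(TBSO)methyl]-1-oxohex-4-en-3-yl]propanedioate F2. NaBH4 reduction gives the hydroxy diester F3, which lactonises (cat. TsOH, toluene) to the trans lactone ester F4. Krapcho demethoxycarbonylation (LiCl, wet DMSO, 130 °C) then gives 7.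

Step 6. Gaseous formaldehyde can oligomerise, add twice, or the product can dehydrate to the α-methylene lactone. The fallback sets out from 7 and returns at 8, replacing the aldol by an alkylation. The same lithium enolate is alkylated with 4-methoxybenzyl chloromethyl ether (THF, −78 °C), again anti to the C4 substituent, to give the 3,4-trans PMB ether F5. Oxidative ether cleavage with DDQ (CH2Cl2/pH 7 buffer) gives 8.

Step 14. After the first oxidation a hydroxy-aldehyde could close to a lactol and be over-oxidised to a lactone, and the new formyl ester centre can epimerise. The fallback sets out from 8 and returns at 18, unveiling the two aldehydes one at a time with orthogonal protection.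
- Alcohol 8 is protected with 4-methoxybenzyl trichloroacetimidate (cat. Sc(OTf)3) as the PMB ether F5.
- LiOH then MeI gives, through the lithium carboxylate F6, the hydroxy methyl ester F7.
- TEMPO/PhI(OAc)2 gives the acid F8, and Mitsunobu coupling with 15 gives the diester F9.
- DDQ frees only the C1 alcohol F10 while the allylic TBS ether stays, so no lactol can form.
- Dess–Martin periodinane/NaHCO3 gives the formyl ester F11.
- HF·pyridine gives the hydroxy aldehyde F12 (in equilibrium with its lactol).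
- MnO2 in CH2Cl2 oxidises only the allylic alcohol of the open form and gives 18.

**Further compounds**
F1 | step 5 | (2E,4E)-4-[(TBSO)methyl]hexa-2,4-dienal | C/C=C(/CO[Si](C)(C)C(C)(C)C)\C=C\C=O
F2 | step 5 | dimethyl 2-[(3S,4E)-4-[(TBSO)methyl]-1-oxohex-4-en-3-yl]propanedioate | C/C=C(/CO[Si](C)(C)C(C)(C)C)[C@@H](CC=O)C(C(=O)OC)C(=O)OC
F3 | step 5 | dimethyl 2-[(3S,4E)-1-hydroxy-4-[(TBSO)methyl]hex-4-en-3-yl]propanedioate | C/C=C(/CO[Si](C)(C)C(C)(C)C)[C@@H](CCO)C(C(=O)OC)C(=O)OC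
F4 | step 5 | methyl (3S,4S)-4-[(2E)-1-(TBSO)but-2-en-2-yl]-2-oxooxane-3-carboxylate | C/C=C(/CO[Si](C)(C)C(C)(C)C)[C@@H](CCO1)[C@@H](C(=O)OC)C1=O
F5 | step 6 | (3S,4S)-4-[(2E)-1-(TBSO)but-2-en-2-yl]-3-{[(4-methoxyphenyl)methoxy]methyl}oxan-2-one | C/C=C(/CO[Si](C)(C)C(C)(C)C)[C@@H](CCO1)[C@@H](COCc2ccc(OC)cc2)C1=O
F6 | step 14 | lithium (2S,3S)-3-[(2E)-1-(TBSO)but-2-en-2-yl]-5-hydroxy-2-{[(4-methoxyphenyl)methoxy]methyl}pentanoate | [Li+].C/C=C(/CO[Si](C)(C)C(C)(C)C)[C@@H](CCO)[C@@H](COCc1ccc(OC)cc1)C([O-])=O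
F7 | step 14 | methyl (2S,3S)-3-[(2E)-1-(TBSO)but-2-en-2-yl]-5-hydroxy-2-{[(4-methoxyphenyl)methoxy]methyl}pentanoate | C/C=C(/CO[Si](C)(C)C(C)(C)C)[C@@H](CCO)[C@@H](COCc1ccc(OC)cc1)C(=O)OC
F8 | step 14 | (3S,4S)-3-[(2E)-1-(TBSO)but-2-en-2-yl]-5-methoxy-4-{[(4-methoxyphenyl)methoxy]methyl}-5-oxopentanoic acid | C/C=C(/CO[Si](C)(C)C(C)(C)C)[C@@H](CC(=O)O)[C@@H](COCc1ccc(OC)cc1)C(=O)OC
F9 | step 14 | 5-{2-[3,4-bis(acetyloxy)phenyl]ethyl} 1-methyl (2S,3S)-3-[(2E)-1-(TBSO)but-2-en-2-yl]-2-{[(4-methoxyphenyl)methoxy]methyl}pentanedioate | C/C=C(/CO[Si](C)(C)C(C)(C)C)[C@@H](CC(=O)OCCc1ccc(OC(C)=O)c(OC(C)=O)c1)[C@@H](COCc1ccc(OC)cc1)C(=O)OC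
F10 | step 14 | 5-{2-[3,4-bis(acetyloxy)phenyl]ethyl} 1-methyl (2S,3S)-3-[(2E)-1-(TBSO)but-2-en-2-yl]-2-(hydroxymethyl)pentanedioate | C/C=C(/CO[Si](C)(C)C(C)(C)C)[C@@H](CC(=O)OCCc1ccc(OC(C)=O)c(OC(C)=O)c1)[C@@H](CO)C(=O)OC
F11 | step 14 | 5-{2-[3,4-bis(acetyloxy)phenyl]ethyl} 1-methyl (2S,3S)-3-[(2E)-1-(TBSO)but-2-en-2-yl]-2-formylpentanedioate | C/C=C(/CO[Si](C)(C)C(C)(C)C)[C@@H](CC(=O)OCCc1ccc(OC(C)=O)c(OC(C)=O)c1)[C@@H](C=O)C(=O)OC
F12 | step 14 | 5-{2-[3,4-bis(acetyloxy)phenyl]ethyl} 1-methyl (2S,3S)-2-formyl-3-[(2E)-1-hydroxybut-2-en-2-yl]pentanedioate | C/C=C(/CO)[C@@H](CC(=O)OCCc1ccc(OC(C)=O)c(OC(C)=O)c1)[C@@H](C=O)C(=O)OC
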